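The earlier runs and the new flask stem from a simulated flask from invented constants.

At early times the earlier runs already show how fast things happen in this flask. L is the substrate, E and D are reagents, and Z and X are products.

| flask | L | E | D | remark | time |
|---|---|---|---|---|---|
| autumn | 0.20 M | 2.5 equiv | 4 equiv | run made earlier |  |
| dawn | 0.20 M | 3.5 equiv | 4 equiv | run made earlier |  |
| summer | 0.20 M | 5.5 equiv | 4 equiv | run made earlier |  |
| winter | 0.10 M | 2.5 equiv | 4 equiv | run made earlier |  |
| delta | 0.20 M | 2.50 equiv (fed, over 80 min) | 4.00 equiv | all else is in the flask from the start; the feed brings no volume worth counting | 2.0 h |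
| epsilon | 0.20 M | 2.50 equiv (fed, over 8.0 min) | 4.00 equiv | all else is in the flask from the start; the feed brings no volume worth counting | 2.0 h |
| gamma | 0.20 M | 2.50 equiv | 4.00 equiv | everything together at the start | 2.0 h |
| beta | 0.20 M (fed, over 80 min) | 2.50 equiv | 4.00 equiv | all else is in the flask from the start; the feed brings no volume worth counting | 2.0 h |

- autumn (time / min: X / %, Z / %): 10.0: 1, 36; 30.0: 4, 71; 60.0: 2, 87; 80.0: 3, 94; 120: 4, 93
- dawn (time / h: X / %, Z / %): 0.500: 8, 34; 1.00: 8, 39; 1.33: 6, 44; 2.00: 6, 47; 2.50: 12, 48
- summer (time / h: X / %, Z / %): 0.200: 15, 1; 0.333: 15, 0; 0.667: 13, 0; 1.33: 10, 3; 2.50: 13, 0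
- winter (time / h: X / %, Z / %): 0.200: 2, 19; 0.333: 1, 34; 0.667: 1, 55; 1.33: 1, 82; 2.50: 1, 92

(readings scatter by 2 percentage points)

- what was read earlier has a scatter of 2 percentage points, one standard deviation

1. the flask that comes out highest in amount of X, in percent of the L charged; "all alike" if 1.5 percentage points covers them all (delta / epsilon / gamma / beta / all alike)
2. amount of X at the end, in percent of the L charged, delta
3. amount of X at the end, in percent of the L charged, epsilon
4. amount of X at the end, in percent of the L charged, gamma
5. amount of X at the end, in percent of the L charged, beta

I take the fastest rung to be the burn of E against D. In the summer run X reads 15% at 12 min and 13% at 150 min, so X is made early and then stands. There E exceeds D by 1.50 equivalents and Z reads 0%, so I read X as Z that met standing E, a follow-up reaction.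

The next rung is the rise of Z. Autumn reads 71% at 30.0 min, which, taken as a first-order rise, reads as a rise time of 24.2 min, slower than that early burn. The feeds make the last rung: 8.0 min lies below the rise time and 80 min above it.

With everything charged together, autumn ends at 4% X. A fed drop of E instead finds whatever Z has grown by its arrival. Let r be feed time over rise time, and I assume that autumn's rise holds as the clock in a fed flask too. Averaging the rise over the feed gives one minus (one minus exp(−r)) over r, which is small for a short feed and tends to unity for a long one. For delta r is 3.30, which gives 70.8% for the overlap, the mean fraction of the final Z already standing when a drop of E arrives. For epsilon r is 0.330 and the overlap 14.8%. The readings give no scale for X under a feed, so I commit to an order: delta, epsilon, gamma near autumn, then beta. I also expect delta's X to be 4.78 times epsilon's.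

The forecast differs: it names gamma, with X at 0.2% for delta, 0.7% for epsilon, 3% for gamma and 0.2% for beta. Its grounds: “Slow E feed keeps E tiny, giving almost no X.”

    L + D → Q (k = 0.240 /M/min)
    D + E → G (k = 2.20 /M/min)
    Q + G → Z (k = 0.470 /M/min)
    E + Z → X (k = 1.40 /M/min)

Delta comes out highest at 38.6%, above epsilon at 11.0%, gamma at 1.65% and beta at 0.0226%. In delta at 1.00 h X stands at 20.6% and Z at 67.9%, and at 1.33 h, the end of the feed, X stands at 37.1% and Z at 60.8%. Delta's X divided by its overlap gives 54.5% of the L charged per unit of overlap. Multiplied by epsilon's overlap of 14.8%, that makes 8.07%, and epsilon stands at 11.0%.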